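Start from the earlier runs, at one temperature, and ask what the south-east charge holds when it is repeated as the north-west run and left for 390 min.

| flask | starting material | coupling partner | time |
|---|---|---|---|
| south-east | 0.800 M | 0.800 M |  |
| north-east | 0.320 M | 0.320 M |  |
| south | 0.800 M | 0.400 M |  |
| east | 2.40 M | 0.800 M |  |
| north-west | 0.800 M | 0.800 M | 390 min |

| south-east run: time / min | south-east run: [target] / M | north-east run: time / min | north-east run: [target] / M | south run: time / min | south run: [target] / M | east run: time / min | east run: [target] / M |
|---|---|---|---|---|---|---|---|
| 16 | 0.0612 | 16 | 0.0117 | 16 | 0.0312 | 16 | 0.1672 |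
| 32 | 0.1058 | 32 | 0.0194 | 32 | 0.0579 | 32 | 0.2695 |
| 49 | 0.1499 | 49 | 0.0227 | 49 | 0.0814 | 49 | 0.3437 |
| 65 | 0.1744 | 65 | 0.0338 | 65 | 0.0952 | 65 | 0.3818 |
| 81 | 0.1929 | 81 | 0.0369 | 81 | 0.1048 | 81 | 0.3996 |
| 98 | 0.2070 | 98 | 0.0451 | 98 | 0.1214 | 98 | 0.4118 |
| 110 | 0.2151 | 110 | 0.0474 | 110 | 0.1257 | 110 | 0.4138 |
| 130 | 0.2248 | 130 | 0.0527 | 130 | 0.1305 | 130 | 0.4128 |

(readings scatter by 0.002 M)

- how the opening rate goes with [starting material] round the charge of the south-east run: the exponent of the rate at two percent of starting material gone to target (one fixed amount of target, the same in the runs compared)
- how the opening rate goes with [coupling partner] round the charge of the south-east run: the exponent of the rate at two percent of starting material gone to target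
- target in the north-west run at 390 min, as a share of the starting material charged

- Overall: starting material + coupling partner -> target.
- Constant volume, constant temperature.
- "The second partner" is coupling partner.
- An order is taken over about fifteen percent of the charge, up and down.

Settle the orders first, letting the readings at 16 min stand in for the opening rates; this compares the runs at one fixed time, not at one fixed amount of target, so it gives only a rough exponent. With coupling partner at 0.400 M instead of 0.800 M, the south run reads 0.510 of the south-east target, an exponent of 0.972. With starting material at 2.40 M instead of 0.800 M, the east run reads 2.73 of it, an exponent of 0.915. Expect both orders near 1.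

Now bracket the north-west target from above. In the south-east run, each gain of about half an hour is 0.546 of the one before. Sum that shrinking series onto the last reading, and the ceiling is 30.8% of the charge.

For the floor, look at the east run, whose coupling partner is the limiting reagent. Its target reads 0.4138 M at 110 min and 0.4128 M at 130 min, so it stands nearly still, but a slow fall could hide in the scatter. Call the fade allowance 0.00115 min⁻¹ the steepest fractional fall per minute that these readings admit at 3 standard deviations of their difference. Suppose the south-east target stops rising at its last reading and then fades at this allowance. It keeps 0.742 of itself by 390 min, which puts the floor at 20.9%.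

The forecast gives orders of 1 and 1 and a north-west target of 32%, within 30% to 34%, holding that “by 390 min it is dead”, so its central value stands higher than my ceiling.

The flask gives orders of 1.0 and 1.0 and a target of 22.0%, higher than the floor and lower than the ceiling.

    starting material + coupling partner ⇌ target + by-product (0.006600 M⁻¹ min⁻¹, 0.01398 M⁻¹ min⁻¹)
    target → decomposed product (0.001386 min⁻¹)
    starting material → decomposed substrate (0.002382 min⁻¹)

The north-west target ends low because of the loss of target to decomposed product together with the loss of starting material to decomposed substrate. From the last south-east reading to this result, the fall works out at 9.34 × 10⁻⁴ min⁻¹, less than the fade allowance. Without the loss of target to decomposed product, the north-west run gives 31.6%, against 22.0% in the run as it is.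

The data were computed for an exercise, and the scatter is random.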